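**Plan**

- Retrosynthesis: the depside C(=O)–O bond between the ring A carbonyl and O4 of ring B is cut first, with the ring B carboxyl held as a benzyl ester. In ring A the C1–CO2H and C6–pentyl bonds are then cut together, back to 3,5-dimethoxybenzyne, a pentyl Grignard reagent and CO2. Ring B gives up its carboxyl carbon to return to olivetol.
- Enabling feature: ring A has the carboxyl carbon on C1 and the pentyl chain on the adjacent C6, with an oxygen on C2 beside the carboxyl-bearing carbon and a second oxygen on C4. This is what results when a carbon nucleophile and then an electrophile add across a 3-alkoxyaryne whose triple bond spans C1 and C6.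
- Forward: both benzene rings are bought, so no ring is formed. The ring A acid is made in steps 1–3 (Grignard reagent, aryne carbomagnesiation–carboxylation, chelation-directed demethylation at O2). The ring B phenol is made in steps 4–9 from olivetol (formylation, O4 allylation, O2 methylation, oxidation, benzyl ester, deallylation). The halves are joined in step 10 and the benzyl ester is removed in step 11.
- Stereochemistry: the target has no stereocentre and no stereogenic double bond; regiochemistry is the only selectivity to control.

Key step: step 2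

Assumption: the ortho-hydroxyl of the ring A acid, hydrogen-bonded to its own carboxyl group, is taken to be unreactive enough to stay unprotected in the anhydride-mediated esterification.

**Route**

Step 1
Reactants: 1 1-bromopentane
Product: 2 pentylmagnesium bromide
Conditions: Mg turnings, I2 (cat.), THF, reflux; solution titrated and used directly
Reagents that add atoms: magnesium, [Mg]
Why: Magnesium inserts into the primary C–Br bond (Grignard reagent formation), a standard case for a primary alkyl bromide in THF.

Step 2
Reactants: 3 1-chloro-3,5-dimethoxybenzene; 2 pentylmagnesium bromide; 4 carbon dioxide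
Product: 8 2,4-dimethoxy-6-pentylbenzoic acid, via 2-chloro-4,6-dimethoxyphenyllithium 5 (not isolated), via 3,5-dimethoxybenzyne 6 (not isolated), via 2,4-dimethoxy-6-pentylphenylmagnesium bromide 7 (not isolated)
Conditions: lithium 2,2,6,6-tetramethylpiperidide (LiTMP, 1.1 equiv, from 2,2,6,6-tetramethylpiperidine and n-BuLi), THF, −78 °C; 2 (2.5 equiv), −78 °C → rt; CO2 (g), −40 °C → rt; aq. HCl
Reagents that add atoms: none
Why: LiTMP should remove the proton of 3 that lies between chlorine and a methoxyl, and on warming aryllithium 5 expels LiCl to give aryne 6; the mirror symmetry of 3 makes its two such protons equivalent, so only one aryne can arise. Pentylmagnesium bromide then adds across the strained triple bond with the pentyl group going to the aryne carbon remote from the flanking methoxyl, because the carbon–magnesium bond then develops ortho to oxygen, where the inductive effect of the methoxyl and the distortion of the aryne favour it. Arylmagnesium 7 is carboxylated by CO2 and acid work-up frees acid 8, so the C6–pentyl and C1–carboxyl bonds are both made in one flask. The closest known reaction type is the three-component coupling of base-generated 3-alkoxyarynes with Grignard reagents followed by an electrophilic quench. No ring closes and no stereocentre forms; the one selectivity needed is the regiochemistry of the carbomagnesiation, which the methoxyl beside the triple bond secures, while the hindered amide base and the excess of Grignard reagent should suppress addition of amine or of 5 to the aryne.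

Step 3
Reactants: 8 2,4-dimethoxy-6-pentylbenzoic acid
Product: 10 2-hydroxy-4-methoxy-6-pentylbenzoic acid, via cyclic chloroborate 9 (not isolated)
Conditions: BCl3 (3 equiv), CH2Cl2, −78 → 0 °C; then H2O
Reagents that add atoms: none
Why: BCl3 binds the carboxyl group and then the neighbouring methoxyl oxygen in a six-membered chelate, so chloride cleaves only that O–methyl bond (chelation-directed Lewis acid demethylation of an ortho-methoxy aryl carbonyl compound) and the unchelated 4-methoxyl should survive at low temperature.

Step 4
Reactants: 11 olivetol (5-pentylbenzene-1,3-diol)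
Product: 13 2,4-dihydroxy-6-pentylbenzaldehyde, via aryl iminium chloride 12 (not isolated)
Conditions: POCl3, DMF, 0 °C → rt; then H2O, 50 °C
Reagents that add atoms: N,N-dimethylformamide, CN(C)C=O; water, O
Why: In this Vilsmeier–Haack formylation the chloroiminium ion attacks the resorcinol carbon para to one hydroxyl and ortho to the other, the position normally taken in 5-alkylresorcinols, and aqueous hydrolysis of the iminium salt gives the aldehyde.

Step 5
Reactants: 13 2,4-dihydroxy-6-pentylbenzaldehyde
Product: 14 4-(allyloxy)-2-hydroxy-6-pentylbenzaldehyde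
Conditions: allyl bromide (1.05 equiv), K2CO3, acetone, rt
Reagents that add atoms: allyl bromide, C=CCBr
Why: Williamson etherification should occur only at O4, because the 4-hydroxyl (para to the formyl group) is the more acidic and its phenoxide the more nucleophilic, whereas the 2-hydroxyl is locked in a hydrogen bond to the aldehyde.

Step 6
Reactants: 14 4-(allyloxy)-2-hydroxy-6-pentylbenzaldehyde
Product: 15 4-(allyloxy)-2-methoxy-6-pentylbenzaldehyde
Conditions: MeI (excess), K2CO3, DMF, 40 °C
Reagents that add atoms: iodomethane, CI
Why: The remaining chelated phenol is methylated by Williamson etherification under more forcing conditions, to which the allyl ether and the aldehyde are inert.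

Step 7
Reactants: 15 4-(allyloxy)-2-methoxy-6-pentylbenzaldehyde
Product: 16 4-(allyloxy)-2-methoxy-6-pentylbenzoic acid
Conditions: NaClO2, NaH2PO4, 2-methyl-2-butene (excess), t-BuOH/H2O, rt
Reagents that add atoms: sodium chlorite, [Na+].[O-]Cl=O
Why: Pinnick oxidation converts even a hindered aromatic aldehyde into the acid, and the excess 2-methyl-2-butene traps hypochlorous acid so that the allyl ether and the electron-rich ring should stay untouched.

Step 8
Reactants: 16 4-(allyloxy)-2-methoxy-6-pentylbenzoic acid
Product: 17 benzyl 4-(allyloxy)-2-methoxy-6-pentylbenzoate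
Conditions: BnBr, K2CO3, DMF, rt
Reagents that add atoms: benzyl bromide, BrCc1ccccc1
Why: SN2 alkylation of the carboxylate oxygen by benzyl bromide sidesteps the steric hindrance that the two ortho substituents impose on acyl substitution.

Step 9
Reactants: 17 benzyl 4-(allyloxy)-2-methoxy-6-pentylbenzoate
Product: 18 benzyl 4-hydroxy-2-methoxy-6-pentylbenzoate
Conditions: Pd(PPh3)4 (5 mol %), morpholine, THF, rt
Reagents that add atoms: none
Why: In this Tsuji–Trost-type deallylation zerovalent palladium ionises the allyl aryl ether to a π-allyl complex and the phenoxide, morpholine captures the allyl group, and the benzyl ester is not affected.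

Step 10
Reactants: 10 2-hydroxy-4-methoxy-6-pentylbenzoic acid; 18 benzyl 4-hydroxy-2-methoxy-6-pentylbenzoate
Product: 20 benzyl 4-[(2-hydroxy-4-methoxy-6-pentylbenzoyl)oxy]-2-methoxy-6-pentylbenzoate, via mixed trifluoroacetic anhydride 19 (not isolated)
Conditions: (CF3CO)2O, toluene, rt
Reagents that add atoms: none
Why: Trifluoroacetic anhydride turns the hindered acid into a mixed anhydride that acts as an acylium-type donor and acylates the only free phenol of 18 (mixed-anhydride esterification as used for depsides), while the 2-hydroxyl of 10, hydrogen-bonded to its own carbonyl and sterically flanked, should compete poorly.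

Step 11
Reactants: 20 benzyl 4-[(2-hydroxy-4-methoxy-6-pentylbenzoyl)oxy]-2-methoxy-6-pentylbenzoate
Product: 21 2'-O-methylperlatolic acid
Conditions: H2 (1 atm), 10% Pd/C, EtOAc, rt
Reagents that add atoms: none
Why: Catalytic hydrogenolysis cleaves only the benzylic C–O bond of the benzyl ester; the aryl ester linkage, the methyl ethers and the phenol are inert to hydrogen on palladium.

**Compound list**

1 | 1-bromopentane | CCCCCBr | starting material
2 | pentylmagnesium bromide | CCCCC[Mg]Br | intermediate
3 | 1-chloro-3,5-dimethoxybenzene | COc1cc(Cl)cc(OC)c1 | starting material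
4 | carbon dioxide | O=C=O | starting material
5 | (2-chloro-4,6-dimethoxyphenyl)lithium | [Li]c1c(Cl)cc(OC)cc1OC | intermediate
6 | 3,5-dimethoxybenzyne (1,2-didehydro-3,5-dimethoxybenzene) | COC1=CC(OC)=CC#C1 | intermediate
7 | (2,4-dimethoxy-6-pentylphenyl)magnesium bromide | CCCCCc1cc(OC)cc(OC)c1[Mg]Br | intermediate
8 | 2,4-dimethoxy-6-pentylbenzoic acid | CCCCCc1cc(OC)cc(OC)c1C(=O)O | intermediate
9 | 2-chloro-7-methoxy-5-pentyl-4H-1,3,2-benzodioxaborinin-4-one (cyclic chloroborate bridging the carboxyl oxygen and O2) | CCCCCc1cc(OC)cc2OB(Cl)OC(=O)c12 | intermediate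
10 | 2-hydroxy-4-methoxy-6-pentylbenzoic acid | CCCCCc1cc(OC)cc(O)c1C(=O)O | intermediate
11 | olivetol (5-pentylbenzene-1,3-diol) | CCCCCc1cc(O)cc(O)c1 | starting material
12 | N-[(2,4-dihydroxy-6-pentylphenyl)methylidene]-N-methylmethanaminium chloride | CCCCCc1cc(O)cc(O)c1C=[N+](C)C.[Cl-] | intermediate
13 | 2,4-dihydroxy-6-pentylbenzaldehyde | CCCCCc1cc(O)cc(O)c1C=O | intermediate
14 | 4-(allyloxy)-2-hydroxy-6-pentylbenzaldehyde | CCCCCc1cc(OCC=C)cc(O)c1C=O | intermediate
15 | 4-(allyloxy)-2-methoxy-6-pentylbenzaldehyde | CCCCCc1cc(OCC=C)cc(OC)c1C=O | intermediate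
16 | 4-(allyloxy)-2-methoxy-6-pentylbenzoic acid | CCCCCc1cc(OCC=C)cc(OC)c1C(=O)O | intermediate
17 | benzyl 4-(allyloxy)-2-methoxy-6-pentylbenzoate | CCCCCc1cc(OCC=C)cc(OC)c1C(=O)OCc1ccccc1 | intermediate
18 | benzyl 4-hydroxy-2-methoxy-6-pentylbenzoate | CCCCCc1cc(O)cc(OC)c1C(=O)OCc1ccccc1 | intermediate
19 | 2-hydroxy-4-methoxy-6-pentylbenzoic trifluoroacetic anhydride | CCCCCc1cc(OC)cc(O)c1C(=O)OC(=O)C(F)(F)F | intermediate
20 | benzyl 4-[(2-hydroxy-4-methoxy-6-pentylbenzoyl)oxy]-2-methoxy-6-pentylbenzoate | CCCCCc1cc(OC)cc(O)c1C(=O)Oc1cc(CCCCC)c(C(=O)OCc2ccccc2)c(OC)c1 | intermediate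
21 | 2'-O-methylperlatolic acid, 4-[(2-hydroxy-4-methoxy-6-pentylbenzoyl)oxy]-2-methoxy-6-pentylbenzoic acid | CCCCCc1cc(OC)cc(O)c1C(=O)Oc1cc(CCCCC)c(C(=O)O)c(OC)c1 | target

**Step count**

Total steps: 11. Longest linear sequence: 8 steps (steps 4 to 11, from olivetol). The ring A arm takes steps 1 to 3 before the union.

**Steps most likely to fail**

Step 2. Lithiation may take place between the two methoxyls, where no chloride can be lost. The aryne may also be consumed by aryllithium 5 or by the amide before the Grignard reagent adds, or the hindered arylmagnesium may carboxylate incompletely. The fallback builds the same acid by formylation and oxidation and sets out from olivetol 11. Exhaustive methylation (MeI, K2CO3, DMF) gives 1,3-dimethoxy-5-pentylbenzene F1. Vilsmeier–Haack formylation (POCl3, DMF) next to the chain and para to a methoxyl gives 2,4-dimethoxy-6-pentylbenzaldehyde F2. Pinnick oxidation (NaClO2, NaH2PO4, 2-methyl-2-butene) then gives acid 8, where the route resumes.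

Step 10. The unprotected ortho-hydroxyl of 10 may be acylated (self-condensation or trifluoroacetylation), or the hindered mixed anhydride may transfer its acyl group to 18 too slowly. The fallback masks the hydroxyl and changes the acyl donor; it sets out from 10. Double benzylation (BnBr, K2CO3, DMF, 60 °C) gives benzyl 2-(benzyloxy)-4-methoxy-6-pentylbenzoate F3. Saponification (KOH, DMSO/H2O, 80 °C) gives 2-(benzyloxy)-4-methoxy-6-pentylbenzoic acid F4. Oxalyl chloride with catalytic DMF in CH2Cl2 gives 2-(benzyloxy)-4-methoxy-6-pentylbenzoyl chloride F5. Acylation of phenol 18 (Et3N, DMAP, CH2Cl2) gives benzyl 4-{[2-(benzyloxy)-4-methoxy-6-pentylbenzoyl]oxy}-2-methoxy-6-pentylbenzoate F6. Hydrogenolysis (H2, 10% Pd/C, EtOAc) removes both benzyl groups at once and arrives directly at target 21.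

Step 3. The electron-rich salicylic acid may lose CO2 under the Lewis and Brønsted acidic conditions, or the 4-methoxyl may be cleaved as well on over-reaction. The fallback protects the carboxyl group during the demethylation and sets out from 8. Esterification (MeI, K2CO3, DMF) gives methyl 2,4-dimethoxy-6-pentylbenzoate F7. BCl3 in CH2Cl2 (−78 → 0 °C) removes only the chelated methyl group to give methyl 2-hydroxy-4-methoxy-6-pentylbenzoate F8. Hydrolysis (KOH, DMSO/H2O, 90 °C, cold acidification) returns to acid 10.

**Further compounds**

F1 | step 2 | 1,3-dimethoxy-5-pentylbenzene | CCCCCc1cc(OC)cc(OC)c1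
F2 | step 2 | 2,4-dimethoxy-6-pentylbenzaldehyde | CCCCCc1cc(OC)cc(OC)c1C=O
F3 | step 10 | benzyl 2-(benzyloxy)-4-methoxy-6-pentylbenzoate | CCCCCc1cc(OC)cc(OCc2ccccc2)c1C(=O)OCc1ccccc1
F4 | step 10 | 2-(benzyloxy)-4-methoxy-6-pentylbenzoic acid | CCCCCc1cc(OC)cc(OCc2ccccc2)c1C(=O)O
F5 | step 10 | 2-(benzyloxy)-4-methoxy-6-pentylbenzoyl chloride | CCCCCc1cc(OC)cc(OCc2ccccc2)c1C(=O)Cl
F6 | step 10 | benzyl 4-{[2-(benzyloxy)-4-methoxy-6-pentylbenzoyl]oxy}-2-methoxy-6-pentylbenzoate | CCCCCc1cc(OC)cc(OCc2ccccc2)c1C(=O)Oc1cc(CCCCC)c(C(=O)OCc2ccccc2)c(OC)c1
F7 | step 3 | methyl 2,4-dimethoxy-6-pentylbenzoate | CCCCCc1cc(OC)cc(OC)c1C(=O)OC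
F8 | step 3 | methyl 2-hydroxy-4-methoxy-6-pentylbenzoate | CCCCCc1cc(OC)cc(O)c1C(=O)OC
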